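**Plan**

- Cuts: first the two depside ester bonds (ring A carbonyl to O-4 of ring B, ring B carbonyl to O-4 of ring C). This leaves 2,3,4-trimethoxy-6-methylbenzoic acid and two copies of benzyl orsellinate. Ring A is then cut at C3–C4 and C5–C6.
- Enabling feature: ring A carries the carboxyl at C1, methoxyls at C2, C3 and C4, H at C5 and methyl at C6. A 2-pyrone with 5-CO2Bn, 4-OMe, 3-OMe and 6-Me supplies arene C1, C2, C3 and C6. A CH2=C(OMe)2 unit supplies C5–H and C4–OMe.
- Forward, ring A: the pyrone ring is made from methoxymalonyl dichloride and benzyl acetoacetate and is O-methylated. Cycloaddition with 1,1-dimethoxyethene, then loss of CO2 and methanol, converts it into ring A.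
- Forward, chain: rings B and C come from purchased orsellinic acid. The chain grows A, then A–B, then A–B–C by two rounds of hydrogenolysis and esterification at the unchelated 4-OH of benzyl orsellinate. A last hydrogenolysis frees the acid.
- Stereochemistry: the target has no stereocentre and no double-bond geometry. The selectivities needed are the orientation of the cycloaddition and 4-OH over 2-OH acylation.

Key step: step 5

Assumption: 1,1-dimethoxyethene is taken as a purchasable reagent; it is acid-sensitive, so it is redistilled and handled in base-washed glassware.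

**Step 1**
Reactants: 1 dimethyl methoxymalonate
Product: 2 methoxymalonic acid
Conditions: NaOH (2.2 equiv), MeOH–H2O, 0 °C to rt; then aq. HCl, 0 °C, EtOAc extraction
Reagents that add atoms: sodium hydroxide, [Na+].[OH-]
Why: Saponification of an unhindered malonate diester is fast in the cold, and acidifying below room temperature avoids decarboxylation of the malonic acid.

**Step 2**
Reactants: 2 methoxymalonic acid
Product: 3 methoxymalonyl dichloride
Conditions: (COCl)2 (2.5 equiv), DMF (cat.), CH2Cl2, 0 °C to rt; evaporate, use crude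
Reagents that add atoms: oxalyl chloride, O=C(Cl)C(=O)Cl
Why: DMF-catalysed acid chloride formation with oxalyl chloride, routine for substituted malonic acids, runs at or below room temperature, where the dichloride should neither decarboxylate nor lose HCl.

**Step 3**
Reactants: 3 methoxymalonyl dichloride; 4 benzyl acetoacetate
Product: 5 benzyl 4-hydroxy-3-methoxy-6-methyl-2-oxo-2H-pyran-5-carboxylate
Conditions: toluene, rt to 70 °C, slow N2 sweep
Reagents that add atoms: none
Why: Cyclocondensation of a malonyl dichloride with an enolisable β-keto ester (C-acylation at the α-carbon and O-acylation at the ketone enol oxygen) is the established entry to 5-acyl-4-hydroxy-2-pyrones, and either order of the two acylations leads to the same ring.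

**Step 4**
Reactants: 5 benzyl 4-hydroxy-3-methoxy-6-methyl-2-oxo-2H-pyran-5-carboxylate
Product: 6 benzyl 3,4-dimethoxy-6-methyl-2-oxo-2H-pyran-5-carboxylate
Conditions: Me2SO4, K2CO3, acetone, reflux
Reagents that add atoms: dimethyl sulfate, COS(=O)(=O)OC
Why: Williamson-type O-methylation of the vinylogous acid with a hard electrophile and K2CO3 in acetone is the standard way to 4-methoxy-2-pyrones, and the C3 methoxyl blocks C-alkylation.

**Step 5**
Reactants: 6 benzyl 3,4-dimethoxy-6-methyl-2-oxo-2H-pyran-5-carboxylate; 7 1,1-dimethoxyethene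
Product: 10 benzyl 2,3,4-trimethoxy-6-methylbenzoate, via bicyclic lactone adduct 8 (not isolated), via tetramethoxycyclohexadiene ester 9 (not isolated)
Conditions: 7 (8 equiv), toluene, base-washed sealed tube, 135 °C
Reagents that add atoms: none
Why: The nucleophilic CH2 terminus of 7 attacks pyrone C6, which is both the β-carbon of the C5 benzyl ester and the δ-carbon of the lactone dienoate, while the acetal carbon joins C3, in a strongly asynchronous inverse-electron-demand Diels–Alder reaction that gives the 2-oxabicyclo[2.2.2]octenone 8. Retro-[4+2] extrusion of CO2 from 8 gives the 4,4-dimethoxycyclohexadiene 9, and 1,2-elimination of methanol across C4–C5 aromatises it to 10. The closest known reaction type is the cycloaddition, decarboxylation and elimination sequence of 5-alkoxycarbonyl-2-pyrones (coumalates, isodehydroacetates) with ketene acetals, which delivers 4-alkoxybenzoates. Ring A is closed by an intermolecular [4+2] cycloaddition that makes its C3–C4 and C5–C6 bonds in one operation, with four ring carbons coming from the pyrone and two from 7. The two bridgehead stereocentres of 8 are locked to each other by the bicycle, arise as a racemate and vanish on aromatisation, so no stereocontrol is needed. Only regiocontrol is needed, and the matched polarisation of the partners secures it (largest acceptor coefficient at C6 because of the C5 ester, largest donor coefficient at the CH2 of 7); the donor methoxyls at C3 and C4 should cost rate and not orientation, hence the excess of 7 and the high temperature.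

**Step 6**
Reactants: 10 benzyl 2,3,4-trimethoxy-6-methylbenzoate
Product: 11 2,3,4-trimethoxy-6-methylbenzoic acid
Conditions: H2 (1 atm), 10% Pd/C, EtOAc, rt
Reagents that add atoms: none
Why: Catalytic hydrogenolysis cleaves the benzylic C–O bond and so frees the doubly ortho-substituted acid without the forcing saponification such a hindered ester would need.

**Step 7**
Reactants: 12 orsellinic acid (2,4-dihydroxy-6-methylbenzoic acid)
Product: 13 benzyl orsellinate (benzyl 2,4-dihydroxy-6-methylbenzoate)
Conditions: BnBr, KHCO3, DMF, rt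
Reagents that add atoms: benzyl bromide, BrCc1ccccc1
Why: In this SN2 alkylation KHCO3 deprotonates only the carboxylic acid, so the phenols are not benzylated, and room temperature avoids decarboxylation.

**Step 8**
Reactants: 11 2,3,4-trimethoxy-6-methylbenzoic acid; 13 benzyl orsellinate
Product: 15 benzyl 2-hydroxy-6-methyl-4-[(2,3,4-trimethoxy-6-methylbenzoyl)oxy]benzoate, via acyl trifluoroacetate 14 (not isolated)
Conditions: (CF3CO)2O (3 equiv), toluene, 0 °C to rt
Reagents that add atoms: none
Why: In this mixed-anhydride esterification the acyl trifluoroacetate of an electron-rich 2,6-disubstituted benzoic acid transfers its aroyl group in an acylium-like way, and in 13 only the 4-OH can react because the 2-OH is hydrogen-bonded to the neighbouring ester carbonyl and shielded by it.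

**Step 9**
Reactants: 15 benzyl 2-hydroxy-6-methyl-4-[(2,3,4-trimethoxy-6-methylbenzoyl)oxy]benzoate
Product: 16 2-hydroxy-6-methyl-4-[(2,3,4-trimethoxy-6-methylbenzoyl)oxy]benzoic acid
Conditions: H2 (1 atm), 10% Pd/C, EtOAc, rt; evaporate below 30 °C
Reagents that add atoms: none
Why: Neutral catalytic hydrogenolysis at room temperature removes the benzyl ester, leaves the aryl ester link and the methoxyls untouched, and avoids the thermal decarboxylation typical of orsellinic-type acids.

**Step 10**
Reactants: 16 2-hydroxy-6-methyl-4-[(2,3,4-trimethoxy-6-methylbenzoyl)oxy]benzoic acid; 13 benzyl orsellinate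
Product: 18 benzyl 2-hydroxy-4-({2-hydroxy-6-methyl-4-[(2,3,4-trimethoxy-6-methylbenzoyl)oxy]benzoyl}oxy)-6-methylbenzoate, via didepside acyl trifluoroacetate 17 (not isolated)
Conditions: (CF3CO)2O (3 equiv), toluene, 0 °C to rt
Reagents that add atoms: none
Why: The same mixed-anhydride esterification should apply because the 2-OH of 16 is chelated to its own carboxyl and hindered, the crowded ring A ester resists acyl exchange, and the 4-OH of 13 is the only unchelated phenol present.

**Step 11**
Reactants: 18 benzyl 2-hydroxy-4-({2-hydroxy-6-methyl-4-[(2,3,4-trimethoxy-6-methylbenzoyl)oxy]benzoyl}oxy)-6-methylbenzoate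
Product: 19 2-hydroxy-4-({2-hydroxy-6-methyl-4-[(2,3,4-trimethoxy-6-methylbenzoyl)oxy]benzoyl}oxy)-6-methylbenzoic acid (CNP0332884.0)
Conditions: H2 (1 atm), 10% Pd/C, EtOAc–THF, rt; evaporate below 30 °C
Reagents that add atoms: none
Why: Hydrogenolysis of the terminal benzyl ester is the usual closing move for depsides, since no acid, base or heat reaches the two aryl ester links or the decarboxylation-prone salicylic acid terminus.

**Compound list**

1 | dimethyl methoxymalonate | COC(C(=O)OC)C(=O)OC | starting material
2 | methoxymalonic acid | COC(C(=O)O)C(=O)O | intermediate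
3 | methoxymalonyl dichloride | COC(C(=O)Cl)C(=O)Cl | intermediate
4 | benzyl acetoacetate | CC(=O)CC(=O)OCc1ccccc1 | starting material
5 | benzyl 4-hydroxy-3-methoxy-6-methyl-2-oxo-2H-pyran-5-carboxylate | CC1=C(C(=O)OCc2ccccc2)C(O)=C(OC)C(=O)O1 | intermediate
6 | benzyl 3,4-dimethoxy-6-methyl-2-oxo-2H-pyran-5-carboxylate | CC1=C(C(=O)OCc2ccccc2)C(OC)=C(OC)C(=O)O1 | intermediate
7 | 1,1-dimethoxyethene | C=C(OC)OC | starting material
8 | benzyl 4,5,8,8-tetramethoxy-1-methyl-3-oxo-2-oxabicyclo[2.2.2]oct-5-ene-6-carboxylate (racemic, one enantiomer drawn; not isolated) | C[C@@]12CC(OC)(OC)[C@@](OC)(C(=O)O1)C(OC)=C2C(=O)OCc1ccccc1 | intermediate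
9 | benzyl 4,4,5,6-tetramethoxy-2-methylcyclohexa-1,5-diene-1-carboxylate (not isolated) | CC1=C(C(=O)OCc2ccccc2)C(OC)=C(OC)C(OC)(OC)C1 | intermediate
10 | benzyl 2,3,4-trimethoxy-6-methylbenzoate | COc1cc(C)c(C(=O)OCc2ccccc2)c(OC)c1OC | intermediate
11 | 2,3,4-trimethoxy-6-methylbenzoic acid | COc1cc(C)c(C(=O)O)c(OC)c1OC | intermediate
12 | orsellinic acid (2,4-dihydroxy-6-methylbenzoic acid) | Cc1cc(O)cc(O)c1C(=O)O | starting material
13 | benzyl orsellinate (benzyl 2,4-dihydroxy-6-methylbenzoate) | Cc1cc(O)cc(O)c1C(=O)OCc1ccccc1 | intermediate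
14 | 2,3,4-trimethoxy-6-methylbenzoic trifluoroacetic anhydride (not isolated) | COc1cc(C)c(C(=O)OC(=O)C(F)(F)F)c(OC)c1OC | intermediate
15 | benzyl 2-hydroxy-6-methyl-4-[(2,3,4-trimethoxy-6-methylbenzoyl)oxy]benzoate | COc1cc(C)c(C(=O)Oc2cc(C)c(C(=O)OCc3ccccc3)c(O)c2)c(OC)c1OC | intermediate
16 | 2-hydroxy-6-methyl-4-[(2,3,4-trimethoxy-6-methylbenzoyl)oxy]benzoic acid | COc1cc(C)c(C(=O)Oc2cc(C)c(C(=O)O)c(O)c2)c(OC)c1OC | intermediate
17 | 2-hydroxy-6-methyl-4-[(2,3,4-trimethoxy-6-methylbenzoyl)oxy]benzoic trifluoroacetic anhydride (not isolated) | COc1cc(C)c(C(=O)Oc2cc(C)c(C(=O)OC(=O)C(F)(F)F)c(O)c2)c(OC)c1OC | intermediate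
18 | benzyl 2-hydroxy-4-({2-hydroxy-6-methyl-4-[(2,3,4-trimethoxy-6-methylbenzoyl)oxy]benzoyl}oxy)-6-methylbenzoate | COc1cc(C)c(C(=O)Oc2cc(C)c(C(=O)Oc3cc(C)c(C(=O)OCc4ccccc4)c(O)c3)c(O)c2)c(OC)c1OC | intermediate
19 | 2-hydroxy-4-({2-hydroxy-6-methyl-4-[(2,3,4-trimethoxy-6-methylbenzoyl)oxy]benzoyl}oxy)-6-methylbenzoic acid (CNP0332884.0) | COc1cc(C)c(C(=O)Oc2cc(C)c(C(=O)Oc3cc(C)c(C(=O)O)c(O)c3)c(O)c2)c(OC)c1OC | target

Total step count: 11.
Longest linear sequence: 10 steps (steps 1–6 and 8–11, from dimethyl methoxymalonate).

**Steps most likely to fail**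

**Step 5.** The two donor methoxyls may slow the cycloaddition so much that thermal oligomerisation of the ketene acetal, or conjugate addition at C6 without closure at the crowded C3, wins.
- The fallback sets out from 13 and rejoins the route at 10. Ring A is then derived from the orsellinate ring instead of being built.
- Rieche formylation of 13 (Cl2CHOMe, TiCl4, CH2Cl2, −20 °C) should place the aldehyde at C3, between the two phenols that can hold the titanium. This gives benzyl 3-formyl-2,4-dihydroxy-6-methylbenzoate F1.
- Dakin oxidation (H2O2, NaOH, aq. THF, 0 °C, under N2) should exchange the formyl group for hydroxyl and give benzyl 2,3,4-trihydroxy-6-methylbenzoate F2.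
- Exhaustive O-methylation (Me2SO4, K2CO3, acetone, reflux) should then give 10.

**Step 3.** The dichloride may lose HCl to an alkoxyketene that oligomerises, or the enol may be acylated once without ring closure, before both new bonds are in place.
- The fallback sets out from 1 (with 4 as partner) and rejoins at 5. The two acylations are separated.
- Saponification of one ester of 1 (KOH, 1 equiv, MeOH, 0 °C) should give 2,3-dimethoxy-3-oxopropanoic acid F3.
- Oxalyl chloride with catalytic DMF should give methyl 3-chloro-2-methoxy-3-oxopropanoate F4.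
- Soft-enolisation C-acylation of 4 (MgCl2, pyridine, CH2Cl2, 0 °C) should give 1-benzyl 5-methyl 2-acetyl-4-methoxy-3-oxopentanedioate F5.
- Lactonisation of the acetyl enol oxygen onto the methyl ester (DBU, toluene, 80 °C) should give 5.

**Step 10.** The activated didepside acid may acylate its own 2-OH, or pass on its ring A acyl group by ester exchange, faster than it meets the 4-OH of 13.
- The fallback sets out from 13 (with 11 as the later partner) and rejoins at 18. The B–C ester is made first from monomers and ring A is attached last.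
- Silylation of the unchelated phenol of 13 (TBSCl, imidazole, DMF, rt) should give benzyl 4-[(tert-butyldimethylsilyl)oxy]-2-hydroxy-6-methylbenzoate F6.
- Hydrogenolysis (H2, 10% Pd/C, EtOAc) should give 4-[(tert-butyldimethylsilyl)oxy]-2-hydroxy-6-methylbenzoic acid F7.
- Carbodiimide coupling with a second portion of 13 (DCC, toluene, rt) should give benzyl 4-({4-[(tert-butyldimethylsilyl)oxy]-2-hydroxy-6-methylbenzoyl}oxy)-2-hydroxy-6-methylbenzoate F8.
- Buffered desilylation (Bu4NF, AcOH, THF, 0 °C) should give benzyl 4-[(2,4-dihydroxy-6-methylbenzoyl)oxy]-2-hydroxy-6-methylbenzoate F9.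
- The ring B 4-OH of F9 is its only unchelated phenol, and it should be acylated by 11 under the conditions of step 8 to give 18.

**Further compounds**

F1 | step 5 | benzyl 3-formyl-2,4-dihydroxy-6-methylbenzoate | Cc1cc(O)c(C=O)c(O)c1C(=O)OCc1ccccc1
F2 | step 5 | benzyl 2,3,4-trihydroxy-6-methylbenzoate | Cc1cc(O)c(O)c(O)c1C(=O)OCc1ccccc1
F3 | step 3 | 2,3-dimethoxy-3-oxopropanoic acid (racemic) | COC(C(=O)O)C(=O)OC
F4 | step 3 | methyl 3-chloro-2-methoxy-3-oxopropanoate (racemic) | COC(C(=O)Cl)C(=O)OC
F5 | step 3 | 1-benzyl 5-methyl 2-acetyl-4-methoxy-3-oxopentanedioate (enolisable, no defined configuration) | CC(=O)C(C(=O)OCc1ccccc1)C(=O)C(OC)C(=O)OC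
F6 | step 10 | benzyl 4-[(tert-butyldimethylsilyl)oxy]-2-hydroxy-6-methylbenzoate | Cc1cc(O[Si](C)(C)C(C)(C)C)cc(O)c1C(=O)OCc1ccccc1
F7 | step 10 | 4-[(tert-butyldimethylsilyl)oxy]-2-hydroxy-6-methylbenzoic acid | Cc1cc(O[Si](C)(C)C(C)(C)C)cc(O)c1C(=O)O
F8 | step 10 | benzyl 4-({4-[(tert-butyldimethylsilyl)oxy]-2-hydroxy-6-methylbenzoyl}oxy)-2-hydroxy-6-methylbenzoate | Cc1cc(O[Si](C)(C)C(C)(C)C)cc(O)c1C(=O)Oc1cc(C)c(C(=O)OCc2ccccc2)c(O)c1
F9 | step 10 | benzyl 4-[(2,4-dihydroxy-6-methylbenzoyl)oxy]-2-hydroxy-6-methylbenzoate | Cc1cc(O)cc(O)c1C(=O)Oc1cc(C)c(C(=O)OCc2ccccc2)c(O)c1
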